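## Structural features

The target 22 is a flavone: benzene ring A is fused to the 4-pyranone ring C (O1, C2, C3, C4, C4a, C8a), and C2 carries the para-substituted phenyl ring B. Ring A bears oxygen at C5 (OH), C7 (OH), C8 (OMe) and C8a (the ring oxygen), so only C6 carries hydrogen. C3 holds a prenyl (3-methylbut-2-en-1-yl) enol ether and C4' a prenyl aryl ether; there is no stereocentre. The prenyl ethers are the fragile groups: strong Brønsted or Lewis acid ionises them, hydrogenolysis destroys them, zerovalent palladium can ionise them, and the one on O3 is an allyl vinyl ether that would undergo a Claisen shift on strong heating. Ring A with free phenols is also easily oxidised. The real difficulty is regiochemical: the four oxygens of ring A must be told apart, and ring C must close through the oxygen next to the methoxy group, because closure through the other ortho oxygen gives the 6-methoxy isomer. A second difficulty is to place prenyl on O3 and O4' but not on the more acidic O7, which is best met by bringing both prenyl groups in with the building blocks. The key step exploits that C4 is a carbonyl carbon between C4a and C3: C4 can be carbon monoxide, C4a an aryl iodide, and C3 (with its prenyloxy group), C2 and ring B a single α-alkoxy aryl ketone.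

## Logic of the disconnections

22 from 21: no skeletal bond is cut; the O–H bonds at O5 and O7 are exchanged for O–Si bonds. The reason is that these two phenols must be masked up to the end, both to fix the direction of ring closure and to keep extra phenoxides out of the palladium step, and only fluoride-labile groups come off without harming prenyl ethers. The gain is a ring A with a single free phenol in all earlier compounds. The forward step must cleave two aryl silyl ethers under buffered, cold conditions.

21 from 19 (through 20): the O1–C2 bond is cut and C2 returns to a ketone. Ring C then opens to an acyclic 1,3-diketone whose only free phenol is the one on C8a, so only the 8-methoxy flavone can form. The forward dehydration must use an acid too weak to ionise prenyl ethers or to remove the C5 silyl ether.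

19 from 8, 17 and 18: the C4a–C4 and C3–C4 bonds are cut, so that C4 becomes carbon monoxide. This is the largest simplification: the whole carbon skeleton and every oxygen of 22 come from three components, two of them made independently. The forward step must insert 18 before C–C coupling, acylate the enolate of 17 at carbon, and tolerate a free phenol and two prenyl ethers.

8 from 7: the C4a–I bond is cut. Iodine next to the free phenol defines C4a and thereby the 8-methoxy pattern. The forward iodination must go ortho to the hydroxyl and not to the position between the two silyloxy groups.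

7 from 6, and 6 from 5: first the benzyl group is put back on the C8a oxygen, then the O–CH3 bond at O8 is cut. While the C8 oxygen is a free phenol, its C8a neighbour needs a group that is inert, cannot migrate and leaves later without touching silyl ethers; benzyl does this. The forward methylation must not let the silyl group on the other neighbouring oxygen migrate.

5 from 3 (through 4): the C8–O bond is exchanged for a C8–CHO bond. A phenol flanked by two oxygens and para to a third is an aldehyde carbon in a 2,4,6-trioxygenated benzaldehyde, which is cheap and has its three oxygens already differentiated by chelation. The forward step needs aryl migration to oxygen and a non-basic release of the phenol.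

3 from 2, and 2 from 1: one O–CH2Ph bond and two O–Si bonds are cut. The two ortho hydroxyls of 1 are equivalent, so silylating the para and one ortho hydroxyl and benzylating the chelated one sets all three roles in two steps. The forward silylation must stop at the bis-silyl stage.

17 from 11 and 14 (through 15 and 16): the bond between the carbonyl carbon and ring B is cut. Direct O-alkylation of an α-hydroxy ketone is avoided, because its alkoxide equilibrates with an enediolate; acylation of an aryl Grignard reagent by an N-methoxy-N-methyl amide is clean. The forward step needs single addition.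

11 from 9 and 10, and 14 from 12 and 13: one C–O ether bond is cut in each. Both are Williamson reactions of commercial materials and put each prenyl group in place before any sensitive functionality exists.

## Other disconnections considered

Alternative 1: The cut is C4–C4a; O1–C2 and the C2=C3 double bond are already present in the enol ether acid A1, (E)-2-(benzyloxy)-3-[4-(benzyloxy)phenyl]-3-[3,5-bis(benzyloxy)-2-methoxyphenoxy]prop-2-enoic acid. In the forward direction the carboxyl group of A1 would be activated by a strong dehydrating acid and would acylate ring A in a six-membered Friedel–Crafts closure to the tetrabenzyl ether A2, 3,5,7-tris(benzyloxy)-2-[4-(benzyloxy)phenyl]-8-methoxy-4H-chromen-4-one.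
- In its favour: the aryloxy ring has a single free position ortho to the ether oxygen, activated by one ortho and one para benzyloxy group, so the 8-methoxy pattern is fixed by construction. On this point it equals the chosen plan. It is the better plan in needing no transition metal and no carbon monoxide, and in closing ring C in the key step itself.
- Against it here: acylium chemistry excludes prenyl and silyl ethers, hence the benzyl groups. Hydrogenolysis of A2 would give the tetrol A3, 3,5,7-trihydroxy-2-(4-hydroxyphenyl)-8-methoxy-4H-chromen-4-one, in which the 7-hydroxyl is the most acidic and most easily alkylated. Prenylation of O3 and O4' alone would need a further round of selective protection. A1 is a tetrasubstituted enol ether whose E geometry (aryloxy cis to carboxyl) has to be set, and benzyl ethers ortho to the acylation site may be lost in the acid.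
- Comparison: in structure it gives the right skeleton with the wrong O-substituents; in mechanism it is a cationic process at odds with the fragile groups of 22; in step economy it stands behind the chosen plan, whose key step already carries both prenyl groups and leaves two steps to 22.

Alternative 2: The cuts are C3–C4 and C2=C3. The ring A acid chloride A4, 2-(chlorocarbonyl)-6-methoxy-3,5-bis(tert-butyldimethylsilyloxy)phenyl 4-(prenyloxy)benzoate, would acylate the alkoxymethylene ylide A5, [(prenyloxy)methylidene]triphenylphosphorane. The resulting acylphosphorane A6 would then olefinate the neighbouring aryl ester carbonyl in an intramolecular Wittig reaction to give the bis-silyl flavone A7.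
- In its favour: ring C closes in the key step and only through the ester on the C8a oxygen, so the regiochemistry is as secure as in the chosen plan (equal). A7 differs from 21 only in the silyl group, so one fluoride step finishes the synthesis, one step fewer after the key step (better). Neither palladium nor acid meets the prenyl ethers (better).
- Against it here: A6 is a stabilised, fully substituted ylide and an ester carbonyl is a poor partner for it, so long heating would be needed. That puts at risk the silyl ethers next to carbonyl groups, the aryl ester (acyl migration) and the allyl vinyl ether of the product. Acylation of A5 uses a second equivalent of ylide as base, and A5 derives from an α-halo ether, a class of unstable and hazardous alkylating agents. A4 needs a ring A salicylic acid, that is carboxylation of the same phenol 7 that the chosen plan only iodinates, then O-aroylation and acid chloride formation beside acid-labile silyl ethers.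
- Comparison: in structure the two plans are equal; in mechanism the ester olefination by an α-alkoxy acylphosphorane has less support than the carbonylative α-arylation; in step economy the alternative is shorter after the key step and longer before it. Reliability decides for the chosen plan.

Alternative 3: The cut is C4a–C4, with O1–C2 broken and re-formed during the cascade. The aryl propargyl ether A8, 1-({1-[4-(benzyloxy)phenyl]prop-2-yn-1-yl}oxy)-2-methoxy-3,5-bis(triisopropylsilyloxy)benzene (racemic), is an O-propargyl derivative of phenol 7. On heating it would undergo a [3,3] shift to C4a, enolisation, a 1,5-hydrogen shift and a 6π oxa-electrocyclisation to the 2H-chromene A9, 2-[4-(benzyloxy)phenyl]-8-methoxy-5,7-bis(triisopropylsilyloxy)-2H-chromene (racemic).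
- In its favour: the step is thermal and free of metals and reagents. It closes ring C in the key step, which the chosen key step does not (better). It uses 7 without iodination, one step fewer before the key step (better). Only one ortho position is free, so the regiochemistry is again secure (equal).
- Against it here: A9 has C4 as an sp2 CH and no oxygen on C3. The C4 carbonyl, the C3 oxygen and the C2=C3 double bond must all be introduced by oxidation of an electron-rich chromene that ionises easily to a flavylium ion. These oxidations exclude prenyl groups, hence the benzyl ether on ring B, which must be hydrogenolysed before any prenylation. At that stage O3 and O4' would be the only free hydroxyls and could be prenylated together, a point on which the alternative is at least the equal of the chosen plan. A8 is a doubly activated benzylic propargylic ether that may ionise on formation or on heating, and the shift to the methoxy-bearing ortho carbon competes reversibly.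
- Comparison: in structure the key step reaches the ring system at the wrong oxidation level; in mechanism it is the mildest of all; in step economy about six steps would follow the key step, against two in the chosen plan.

Key step: step 10

Remark: prenyl means 3-methylbut-2-en-1-yl and TIPS means triisopropylsilyl. Diketone 19 is drawn in the keto form, although it should exist together with its enols and with hemiketal 20. The structures of 8, 17 and 19 were checked atom by atom against the numbering of 22; they are consistent and are used without correction.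

## Steps

Step 1
Reactants: 1 2,4,6-trihydroxybenzaldehyde
Product: 2 2-hydroxy-4,6-bis(triisopropylsilyloxy)benzaldehyde
Conditions: TIPSCl (2.1 equiv), imidazole, DMF, 0 °C → rt
Reagents that add atoms: triisopropylsilyl chloride, CC(C)[Si](Cl)(C(C)C)C(C)C
Why: Silyl ether formation; the para hydroxyl and the ortho hydroxyl that is not hydrogen-bonded to the carbonyl oxygen react first, and the last hydroxyl, chelated to the aldehyde, should resist the bulky chloride, as is usual for 2,4,6-trihydroxyaryl carbonyl compounds.

Step 2
Reactants: 2 2-hydroxy-4,6-bis(triisopropylsilyloxy)benzaldehyde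
Product: 3 2-(benzyloxy)-4,6-bis(triisopropylsilyloxy)benzaldehyde
Conditions: BnOH, PPh3, DIAD, THF, 0 °C → rt
Reagents that add atoms: benzyl alcohol, OCc1ccccc1
Why: Mitsunobu etherification of the acidic chelated phenol; no carbonate base is present, so the aryl silyl ethers ortho and para to the aldehyde are not exposed to base-induced cleavage.

Step 3
Reactants: 3 2-(benzyloxy)-4,6-bis(triisopropylsilyloxy)benzaldehyde
Product: 5 2-(benzyloxy)-4,6-bis(triisopropylsilyloxy)phenol, via aryl formate 4 (not isolated)
Conditions: mCPBA, CH2Cl2, 0 °C → rt; aq. Na2S2O3/NaHCO3 wash; then HCl (cat.), MeOH–THF, rt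
Reagents that add atoms: 3-chloroperoxybenzoic acid, O=C(OO)c1cccc(Cl)c1
Why: Baeyer–Villiger (Dakin-type) oxidation in which the electron-rich trioxygenated aryl group migrates in preference to hydrogen; excess peracid is destroyed before the formate is cleaved by acid-catalysed methanolysis, so the new phenol, which sits next to a silyl ether, is never a phenoxide and no oxygen-to-oxygen silyl shift can start.

Step 4
Reactants: 5 2-(benzyloxy)-4,6-bis(triisopropylsilyloxy)phenol
Product: 6 1-(benzyloxy)-2-methoxy-3,5-bis(triisopropylsilyloxy)benzene
Conditions: MeOH, PPh3, DIAD, THF, 0 °C → rt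
Reagents that add atoms: methanol, CO
Why: Mitsunobu O-methylation; the phenoxide exists only as a short-lived ion pair that is methylated at once, which should keep the neighbouring TIPS group in place, and the benzyl ether on the other side cannot migrate.

Step 5
Reactants: 6 1-(benzyloxy)-2-methoxy-3,5-bis(triisopropylsilyloxy)benzene
Product: 7 2-methoxy-3,5-bis(triisopropylsilyloxy)phenol
Conditions: H2 (1 atm), Pd/C (10 wt %), EtOAc, rt
Reagents that add atoms: none
Why: Hydrogenolysis of a benzyl aryl ether; aryl TIPS ethers and the methyl ether are inert, and neither a prenyl group nor an iodide is present yet.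

Step 6
Reactants: 7 2-methoxy-3,5-bis(triisopropylsilyloxy)phenol
Product: 8 2-iodo-6-methoxy-3,5-bis(triisopropylsilyloxy)phenol
Conditions: NIS (1.0 equiv), CH2Cl2, −20 → 0 °C, dark
Reagents that add atoms: N-iodosuccinimide, O=C1CCC(=O)N1I
Why: Electrophilic aromatic iodination of an activated phenol; both open positions are activated, but the one para to the hydroxyl lies between two triisopropylsilyloxy groups and is shielded, so substitution should occur ortho to the free hydroxyl, and one equivalent at low temperature limits di-iodination and oxidation.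

Step 7
Reactants: 9 3-methylbut-2-en-1-ol (prenol), 10 2-chloro-N-methoxy-N-methylacetamide
Product: 11 N-methoxy-N-methyl-2-(prenyloxy)acetamide
Conditions: NaH, THF, 0 °C; then 10, 0 °C → rt
Reagents that add atoms: none
Why: Williamson ether synthesis; sodium prenoxide displaces chloride at the carbonyl-activated carbon (SN2), and the N-methoxy-N-methyl amide is not attacked by the alkoxide under these conditions.

Step 8
Reactants: 12 4-bromophenol, 13 1-bromo-3-methylbut-2-ene (prenyl bromide)
Product: 14 1-bromo-4-(prenyloxy)benzene
Conditions: K2CO3, acetone, reflux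
Reagents that add atoms: none
Why: Williamson O-alkylation of a phenoxide with a primary allylic bromide; acetone favours O- over C-alkylation and direct over allylic (SN2') substitution.

Step 9
Reactants: 14 1-bromo-4-(prenyloxy)benzene, 11 N-methoxy-N-methyl-2-(prenyloxy)acetamide
Product: 17 2-(prenyloxy)-1-[4-(prenyloxy)phenyl]ethan-1-one, via aryl Grignard reagent 15 (not isolated), via magnesium hemiaminal adduct 16 (not isolated)
Conditions: Mg, THF, rt → 40 °C; then 11, THF, 0 °C; aq. NH4Cl
Reagents that add atoms: none
Why: Weinreb ketone synthesis; Grignard reagent 15 adds once to amide 11 to give the chelated tetrahedral adduct 16, which collapses to the ketone only on aqueous work-up, so no tertiary alcohol forms and no enolisable α-hydroxy ketone ever has to be alkylated.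

Step 10
Reactants: 8 2-iodo-6-methoxy-3,5-bis(triisopropylsilyloxy)phenol, 17 2-(prenyloxy)-1-[4-(prenyloxy)phenyl]ethan-1-one (1.5 equiv), 18 carbon monoxide
Product: 19 1-[2-hydroxy-3-methoxy-4,6-bis(triisopropylsilyloxy)phenyl]-2-(prenyloxy)-3-[4-(prenyloxy)phenyl]propane-1,3-dione (racemic)
Conditions: Pd(OAc)2 (5 mol %), Xantphos (7.5 mol %), CO (1 atm), MgCl2 (3 equiv), Et3N (5 equiv), 1,4-dioxane, 80 °C; aq. citric acid
Reagents that add atoms: none
Why: Pd(OAc)2 is reduced in the flask to a zerovalent palladium–Xantphos complex that inserts into the C4a–I bond of 8, and migratory insertion of 18, fast for this di-ortho-substituted aryl group, gives an aroylpalladium iodide. MgCl2 and Et3N enolise the α-alkoxy ketone 17 by chelation-assisted soft enolisation; the magnesium enolate replaces iodide on palladium, C–C reductive elimination forms the C3–C4 bond, and the product leaves the equilibrium as its magnesium 1,3-diketonate. The closest known reaction type is the palladium-catalysed carbonylative α-arylation of ketones with aryl iodides to 1,3-diketones, applied here to an α-alkoxy ketone and a hindered o-iodophenol. No ring closes, and the one new stereocentre (C2 of the dione) is not controlled: it forms racemic, is enolisable and disappears in step 11. Three selectivities are needed: carbonylation before C–C coupling, secured by the two ortho substituents (fast CO insertion, slow direct arylation) and the CO atmosphere; carbon over oxygen acylation of the enolate, favoured by the chelated magnesium enolate and the stable diketonate; and enolate over phenoxide capture of the aroylpalladium, helped by the phenoxide being flanked by the methoxy group and the reacting carbon and being held on magnesium. Soft enolisation also keeps the concentration of free enolate low, which should suppress sigmatropic shifts of the O-prenyl group, and the trisubstituted prenyl ethers are poor substrates for ionisation by zerovalent palladium compared with the aryl iodide. The place of iodine next to the only free phenol fixes C4a and hence the 8-methoxy pattern.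

Step 11
Reactants: 19 1-[2-hydroxy-3-methoxy-4,6-bis(triisopropylsilyloxy)phenyl]-2-(prenyloxy)-3-[4-(prenyloxy)phenyl]propane-1,3-dione
Product: 21 8-methoxy-3-(prenyloxy)-2-[4-(prenyloxy)phenyl]-5,7-bis(triisopropylsilyloxy)-4H-chromen-4-one, via hemiketal 20 (not isolated)
Conditions: PPTS (0.2 equiv), MgSO4, toluene, 60 °C
Reagents that add atoms: none
Why: Cyclodehydration of an o-hydroxyaryl 1,3-diketone; the only free phenol adds to the ring B carbonyl (6-exo-trig) to give hemiketal 20, and the weak pyridinium acid promotes loss of water through an oxocarbenium ion stabilised by O1 and the 4-alkoxyphenyl group, while being too weak to ionise prenyl ethers or cleave aryl TIPS ethers; the C5 oxygen is silylated, so only the 8-methoxy flavone can form.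

Step 12
Reactants: 21 8-methoxy-3-(prenyloxy)-2-[4-(prenyloxy)phenyl]-5,7-bis(triisopropylsilyloxy)-4H-chromen-4-one
Product: 22 5,7-dihydroxy-8-methoxy-3-(prenyloxy)-2-[4-(prenyloxy)phenyl]-4H-chromen-4-one
Conditions: Bu4NF (2.2 equiv), AcOH (2.5 equiv), THF, 0 °C
Reagents that add atoms: none
Why: Fluoride-induced cleavage of the two aryl silyl ethers; acetic acid buffers the phenoxides, prenyl ethers are inert to fluoride, and the temperature stays far below that of a Claisen shift of the 3-O-prenyl enol ether.

## Compound list

1 | 2,4,6-trihydroxybenzaldehyde | O=Cc1c(O)cc(O)cc1O | starting material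
2 | 2-hydroxy-4,6-bis(triisopropylsilyloxy)benzaldehyde | O=Cc1c(O)cc(O[Si](C(C)C)(C(C)C)C(C)C)cc1O[Si](C(C)C)(C(C)C)C(C)C | intermediate
3 | 2-(benzyloxy)-4,6-bis(triisopropylsilyloxy)benzaldehyde | O=Cc1c(OCc2ccccc2)cc(O[Si](C(C)C)(C(C)C)C(C)C)cc1O[Si](C(C)C)(C(C)C)C(C)C | intermediate
4 | 2-(benzyloxy)-4,6-bis(triisopropylsilyloxy)phenyl formate | O=COc1c(OCc2ccccc2)cc(O[Si](C(C)C)(C(C)C)C(C)C)cc1O[Si](C(C)C)(C(C)C)C(C)C | intermediate
5 | 2-(benzyloxy)-4,6-bis(triisopropylsilyloxy)phenol | Oc1c(OCc2ccccc2)cc(O[Si](C(C)C)(C(C)C)C(C)C)cc1O[Si](C(C)C)(C(C)C)C(C)C | intermediate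
6 | 1-(benzyloxy)-2-methoxy-3,5-bis(triisopropylsilyloxy)benzene | COc1c(OCc2ccccc2)cc(O[Si](C(C)C)(C(C)C)C(C)C)cc1O[Si](C(C)C)(C(C)C)C(C)C | intermediate
7 | 2-methoxy-3,5-bis(triisopropylsilyloxy)phenol | COc1c(O)cc(O[Si](C(C)C)(C(C)C)C(C)C)cc1O[Si](C(C)C)(C(C)C)C(C)C | intermediate
8 | 2-iodo-6-methoxy-3,5-bis(triisopropylsilyloxy)phenol | COc1c(O)c(I)c(O[Si](C(C)C)(C(C)C)C(C)C)cc1O[Si](C(C)C)(C(C)C)C(C)C | intermediate
9 | 3-methylbut-2-en-1-ol (prenol) | CC(C)=CCO | starting material
10 | 2-chloro-N-methoxy-N-methylacetamide | CON(C)C(=O)CCl | starting material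
11 | N-methoxy-N-methyl-2-[(3-methylbut-2-en-1-yl)oxy]acetamide | CON(C)C(=O)COCC=C(C)C | intermediate
12 | 4-bromophenol | Oc1ccc(Br)cc1 | starting material
13 | 1-bromo-3-methylbut-2-ene (prenyl bromide) | CC(C)=CCBr | starting material
14 | 1-bromo-4-[(3-methylbut-2-en-1-yl)oxy]benzene | CC(C)=CCOc1ccc(Br)cc1 | intermediate
15 | {4-[(3-methylbut-2-en-1-yl)oxy]phenyl}magnesium bromide | CC(C)=CCOc1ccc([Mg]Br)cc1 | intermediate
16 | bromomagnesium 1-[methoxy(methyl)amino]-2-(prenyloxy)-1-[4-(prenyloxy)phenyl]ethan-1-olate (racemic) | CC(C)=CCOCC(O[Mg]Br)(N(C)OC)c1ccc(OCC=C(C)C)cc1 | intermediate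
17 | 2-[(3-methylbut-2-en-1-yl)oxy]-1-{4-[(3-methylbut-2-en-1-yl)oxy]phenyl}ethan-1-one | CC(C)=CCOCC(=O)c1ccc(OCC=C(C)C)cc1 | intermediate
18 | carbon monoxide | [C-]#[O+] | starting material
19 | 1-[2-hydroxy-3-methoxy-4,6-bis(triisopropylsilyloxy)phenyl]-2-(prenyloxy)-3-[4-(prenyloxy)phenyl]propane-1,3-dione (racemic) | COc1c(O)c(C(=O)C(OCC=C(C)C)C(=O)c2ccc(OCC=C(C)C)cc2)c(O[Si](C(C)C)(C(C)C)C(C)C)cc1O[Si](C(C)C)(C(C)C)C(C)C | intermediate
20 | 2-hydroxy-8-methoxy-3-(prenyloxy)-2-[4-(prenyloxy)phenyl]-5,7-bis(triisopropylsilyloxy)-2,3-dihydro-4H-chromen-4-one (racemic, mixture of diastereomers) | COc1c(O[Si](C(C)C)(C(C)C)C(C)C)cc(O[Si](C(C)C)(C(C)C)C(C)C)c2C(=O)C(OCC=C(C)C)C(O)(c3ccc(OCC=C(C)C)cc3)Oc12 | intermediate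
21 | 8-methoxy-3-(prenyloxy)-2-[4-(prenyloxy)phenyl]-5,7-bis(triisopropylsilyloxy)-4H-chromen-4-one | COc1c(O[Si](C(C)C)(C(C)C)C(C)C)cc(O[Si](C(C)C)(C(C)C)C(C)C)c2c(=O)c(OCC=C(C)C)c(-c3ccc(OCC=C(C)C)cc3)oc12 | intermediate
22 | 5,7-dihydroxy-8-methoxy-3-(prenyloxy)-2-[4-(prenyloxy)phenyl]-4H-chromen-4-one | COc1c(O)cc(O)c2c(=O)c(OCC=C(C)C)c(-c3ccc(OCC=C(C)C)cc3)oc12 | target

## Step count and least certain steps

Total: 12 steps. Longest linear sequence: 9 steps (steps 1–6, 10, 11, 12). The ketone arm (steps 7–9) is two steps deep, with steps 7 and 8 run in parallel.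

Step 10 (key step). Several things may go wrong:
- capture of the aroylpalladium by the magnesium phenoxide of a second molecule of 8 (ester formation and oligomerisation), or O-acylation of the enolate;
- stalling or reduction of the hindered acylpalladium if enolate transfer is slow;
- ionisation of the aryl prenyl ether by zerovalent palladium, since a 4-acylphenoxide is a fair leaving group;
- sigmatropic rearrangement of the prenyloxy enolate at 80 °C.

The fallback leaves the route at 8 and returns to it at 19; it replaces the three-component coupling by a Baker–Venkataraman sequence without palladium or CO. Deprotonation of 8 with MeMgCl and iodine–magnesium exchange with i-PrMgCl·LiCl (THF, −20 °C) should give chloromagnesium 2-(chloromagnesio)-6-methoxy-3,5-bis(triisopropylsilyloxy)phenolate F1. Acylation of this species by Weinreb amide 11 gives 1-[2-hydroxy-3-methoxy-4,6-bis(triisopropylsilyloxy)phenyl]-2-(prenyloxy)ethan-1-one F2. Grignard reagent 15 (from 14) is carboxylated with CO2 to 4-(prenyloxy)benzoic acid F3. Steglich esterification of the phenol of F2 with F3 (EDC·HCl, DMAP, CH2Cl2) gives 2-methoxy-6-[2-(prenyloxy)acetyl]-3,5-bis(triisopropylsilyloxy)phenyl 4-(prenyloxy)benzoate F4. LiN(SiMe3)2 (THF, −78 → 0 °C) then moves the aroyl group from oxygen to the α-carbon and gives 19.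

Step 6. Substitution may occur at the position between the two silyloxy groups (para to the hydroxyl) instead of ortho to it; a second iodination or oxidation of the electron-rich phenol to a quinone may also compete. The fallback leaves at 7 and returns at 8; it replaces electrophilic substitution by directed ortho-metalation. Phenol 7 is converted (MOMCl, i-Pr2NEt, CH2Cl2) into 2-methoxy-1-(methoxymethoxy)-3,5-bis(triisopropylsilyloxy)benzene F5. n-BuLi (THF, −78 °C) removes the only hydrogen ortho to the directing acetal and gives [3-methoxy-2-(methoxymethoxy)-4,6-bis(triisopropylsilyloxy)phenyl]lithium F6. Iodine then gives 2-iodo-6-methoxy-1-(methoxymethoxy)-3,5-bis(triisopropylsilyloxy)benzene F7, and catalytic HCl in MeOH removes the acetal to give 8.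

Step 4 (and the release of the phenol in step 3). The TIPS group may shift from the neighbouring oxygen to the phenoxide oxygen before methyl transfer, which would put the methyl group on O7; the doubly flanked phenol may also react slowly. The fallback leaves at 1 and returns at 6; it keeps silicon out of the molecule until the methyl ether is in place.
- 1 is converted (MOMCl, i-Pr2NEt) into 2-hydroxy-4,6-bis(methoxymethoxy)benzaldehyde F8.
- Benzylation (BnBr, K2CO3, DMF) gives 2-(benzyloxy)-4,6-bis(methoxymethoxy)benzaldehyde F9.
- Baeyer–Villiger oxidation (mCPBA, NaHCO3, CH2Cl2) gives 2-(benzyloxy)-4,6-bis(methoxymethoxy)phenyl formate F10, and methanolysis (K2CO3, MeOH) gives 2-(benzyloxy)-4,6-bis(methoxymethoxy)phenol F11.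
- Methylation (MeI, K2CO3, acetone) gives 1-(benzyloxy)-2-methoxy-3,5-bis(methoxymethoxy)benzene F12.
- Acid methanolysis (HCl, MeOH, 50 °C) gives 5-(benzyloxy)-4-methoxybenzene-1,3-diol F13.
- Silylation (TIPSCl, imidazole, DMF) gives 6.

Step 11. The dehydration may stall at the hemiketal under an acid weak enough for the prenyl ethers. Stronger acid may ionise the prenyl ethers or remove the C5 silyl ether, which would open the second mode of ring closure. The fallback leaves at 19 and returns at 21; it replaces acid catalysis by activation and base-induced elimination. SOCl2 and pyridine (CH2Cl2, −10 → 0 °C) should convert the hemiketal form into 8-methoxy-4-oxo-3-(prenyloxy)-2-[4-(prenyloxy)phenyl]-5,7-bis(triisopropylsilyloxy)-3,4-dihydro-2H-chromen-2-yl sulfurochloridite F14. Pyridine then removes the acidic C3 hydrogen with loss of the leaving group and gives 21.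

## Further compounds

F1 | step 10 | chloromagnesium 2-(chloromagnesio)-6-methoxy-3,5-bis(triisopropylsilyloxy)phenolate | COc1c(O[Mg]Cl)c([Mg]Cl)c(O[Si](C(C)C)(C(C)C)C(C)C)cc1O[Si](C(C)C)(C(C)C)C(C)C
F2 | step 10 | 1-[2-hydroxy-3-methoxy-4,6-bis(triisopropylsilyloxy)phenyl]-2-(prenyloxy)ethan-1-one | COc1c(O)c(C(=O)COCC=C(C)C)c(O[Si](C(C)C)(C(C)C)C(C)C)cc1O[Si](C(C)C)(C(C)C)C(C)C
F3 | step 10 | 4-(prenyloxy)benzoic acid | CC(C)=CCOc1ccc(C(=O)O)cc1
F4 | step 10 | 2-methoxy-6-[2-(prenyloxy)acetyl]-3,5-bis(triisopropylsilyloxy)phenyl 4-(prenyloxy)benzoate | COc1c(OC(=O)c2ccc(OCC=C(C)C)cc2)c(C(=O)COCC=C(C)C)c(O[Si](C(C)C)(C(C)C)C(C)C)cc1O[Si](C(C)C)(C(C)C)C(C)C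
F5 | step 6 | 2-methoxy-1-(methoxymethoxy)-3,5-bis(triisopropylsilyloxy)benzene | COCOc1cc(O[Si](C(C)C)(C(C)C)C(C)C)cc(O[Si](C(C)C)(C(C)C)C(C)C)c1OC
F6 | step 6 | [3-methoxy-2-(methoxymethoxy)-4,6-bis(triisopropylsilyloxy)phenyl]lithium | COCOc1c([Li])c(O[Si](C(C)C)(C(C)C)C(C)C)cc(O[Si](C(C)C)(C(C)C)C(C)C)c1OC
F7 | step 6 | 2-iodo-6-methoxy-1-(methoxymethoxy)-3,5-bis(triisopropylsilyloxy)benzene | COCOc1c(I)c(O[Si](C(C)C)(C(C)C)C(C)C)cc(O[Si](C(C)C)(C(C)C)C(C)C)c1OC
F8 | step 4 | 2-hydroxy-4,6-bis(methoxymethoxy)benzaldehyde | O=Cc1c(O)cc(OCOC)cc1OCOC
F9 | step 4 | 2-(benzyloxy)-4,6-bis(methoxymethoxy)benzaldehyde | O=Cc1c(OCc2ccccc2)cc(OCOC)cc1OCOC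
F10 | step 4 | 2-(benzyloxy)-4,6-bis(methoxymethoxy)phenyl formate | O=COc1c(OCc2ccccc2)cc(OCOC)cc1OCOC
F11 | step 4 | 2-(benzyloxy)-4,6-bis(methoxymethoxy)phenol | Oc1c(OCc2ccccc2)cc(OCOC)cc1OCOC
F12 | step 4 | 1-(benzyloxy)-2-methoxy-3,5-bis(methoxymethoxy)benzene | COc1c(OCc2ccccc2)cc(OCOC)cc1OCOC
F13 | step 4 | 5-(benzyloxy)-4-methoxybenzene-1,3-diol | COc1c(OCc2ccccc2)cc(O)cc1O
F14 | step 11 | 8-methoxy-4-oxo-3-(prenyloxy)-2-[4-(prenyloxy)phenyl]-5,7-bis(triisopropylsilyloxy)-3,4-dihydro-2H-chromen-2-yl sulfurochloridite (racemic, mixture of diastereomers) | COc1c(O[Si](C(C)C)(C(C)C)C(C)C)cc(O[Si](C(C)C)(C(C)C)C(C)C)c2C(=O)C(OCC=C(C)C)C(OS(=O)Cl)(c3ccc(OCC=C(C)C)cc3)Oc12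
A1 | alternative 1 | (E)-2-(benzyloxy)-3-[4-(benzyloxy)phenyl]-3-[3,5-bis(benzyloxy)-2-methoxyphenoxy]prop-2-enoic acid | COc1c(OCc2ccccc2)cc(OCc2ccccc2)cc1O/C(c1ccc(OCc2ccccc2)cc1)=C(/OCc1ccccc1)C(=O)O
A2 | alternative 1 | 3,5,7-tris(benzyloxy)-2-[4-(benzyloxy)phenyl]-8-methoxy-4H-chromen-4-one | COc1c(OCc2ccccc2)cc(OCc2ccccc2)c2c(=O)c(OCc3ccccc3)c(-c3ccc(OCc4ccccc4)cc3)oc12
A3 | alternative 1 | 3,5,7-trihydroxy-2-(4-hydroxyphenyl)-8-methoxy-4H-chromen-4-one | COc1c(O)cc(O)c2c(=O)c(O)c(-c3ccc(O)cc3)oc12
A4 | alternative 2 | 2-(chlorocarbonyl)-6-methoxy-3,5-bis(tert-butyldimethylsilyloxy)phenyl 4-(prenyloxy)benzoate | COc1c(OC(=O)c2ccc(OCC=C(C)C)cc2)c(C(=O)Cl)c(O[Si](C)(C)C(C)(C)C)cc1O[Si](C)(C)C(C)(C)C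
A5 | alternative 2 | [(prenyloxy)methylidene]triphenylphosphorane | CC(C)=CCOC=P(c1ccccc1)(c1ccccc1)c1ccccc1
A6 | alternative 2 | 2-methoxy-6-[2-(prenyloxy)-2-(triphenylphosphoranylidene)acetyl]-3,5-bis(tert-butyldimethylsilyloxy)phenyl 4-(prenyloxy)benzoate | COc1c(OC(=O)c2ccc(OCC=C(C)C)cc2)c(C(=O)C(OCC=C(C)C)=P(c2ccccc2)(c2ccccc2)c2ccccc2)c(O[Si](C)(C)C(C)(C)C)cc1O[Si](C)(C)C(C)(C)C
A7 | alternative 2 | 5,7-bis(tert-butyldimethylsilyloxy)-8-methoxy-3-(prenyloxy)-2-[4-(prenyloxy)phenyl]-4H-chromen-4-one | COc1c(O[Si](C)(C)C(C)(C)C)cc(O[Si](C)(C)C(C)(C)C)c2c(=O)c(OCC=C(C)C)c(-c3ccc(OCC=C(C)C)cc3)oc12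
A8 | alternative 3 | 1-({1-[4-(benzyloxy)phenyl]prop-2-yn-1-yl}oxy)-2-methoxy-3,5-bis(triisopropylsilyloxy)benzene (racemic) | C#CC(Oc1cc(O[Si](C(C)C)(C(C)C)C(C)C)cc(O[Si](C(C)C)(C(C)C)C(C)C)c1OC)c1ccc(OCc2ccccc2)cc1
A9 | alternative 3 | 2-[4-(benzyloxy)phenyl]-8-methoxy-5,7-bis(triisopropylsilyloxy)-2H-chromene (racemic) | COc1c(O[Si](C(C)C)(C(C)C)C(C)C)cc(O[Si](C(C)C)(C(C)C)C(C)C)c2C=CC(c3ccc(OCc4ccccc4)cc3)Oc12
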